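**Retrosynthetic overview** (eudesmane numbering: ring A = C1–C5/C10, ring B = C5–C10, side chain C11–C13 on C7, acyloxy on C9, carbinol at C4; β = face of the C10 methyl)
1. Target ⇐ oxidation of C12 (SeO2, then TEMPO/chlorite) and O-acylation at C9 of a 7α-isopropenyl-9β-ol, which ⇐ axial cuprate addition and thermodynamic ketone reduction on a trans-fused Δ7-en-9-one.
2. Ring B is not annulated as a six-membered ring: it comes from the five-membered ring C9–C10–C5–C6–C7 of a trans-hydrindan-1-one by insertion of one carbon (C8, from CH2I2) between C9 and C7, through a siloxycyclopropane and its Fe(III) ring enlargement.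
3. Enabling feature: the C9 carbonyl lies between the quaternary C10 (methyl, no hydrogen) and the C7 methylene, so enol ether formation, cyclopropanation, bond scission and HCl loss can occur on one side only, and the Δ7-en-9-one makes C7 an enone β-carbon for axial (α) delivery of the side chain.
4. The hydrindanone ⇐ (S)-4-methyl Hajos–Parrish ketone by Luche reduction, Myers reductive transposition (trans fusion) and Mukaiyama hydration (C4 carbinol).
5. Ring order: cyclopentane (bought as the 1,3-dione) → ring A (amino-acid-catalysed aldol condensation) → ring B by one-carbon expansion of the cyclopentane.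

Key step: step 9

Remark on the structure: read from the SMILES, the target is (4R,5R,7R,9S,10S), i.e. a trans-decalin with C10-CH3 β (axial), H-5 α, 4α-OH/4β-CH3, 9β-acyloxy (equatorial) and the C7 acrylic acid unit α (axial, cis to H-5); the ester is (S)-3-methylpentanoate.
Assumption: (S)-3-methylpentanoic acid 19 is taken as a commercial building block.

**Step 1**
Reactants: 1 2-methylcyclopentane-1,3-dione; 2 ethyl vinyl ketone (pent-1-en-3-one)
Product: 3 2-methyl-2-(3-oxopentyl)cyclopentane-1,3-dione
Conditions: H2O, AcOH (cat.), 75 °C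
Reagents that add atoms: none
Why: Michael addition of the acidic 1,3-dione to the vinyl ketone (first half of a Robinson annulation) needs only water and a trace of acid; the product is achiral.

**Step 2**
Reactants: 3 2-methyl-2-(3-oxopentyl)cyclopentane-1,3-dione
Product: 5 (S)-4,7a-dimethyl-2,3,7,7a-tetrahydro-1H-indene-1,5(6H)-dione, via ketol 4 (not isolated)
Conditions: L-phenylalanine (1 equiv), (1S)-(+)-10-camphorsulfonic acid (0.5 equiv), DMF, 30 → 70 °C
Reagents that add atoms: none
Why: Hajos–Parrish–Eder–Sauer–Wiechert aldol condensation: the L-amino acid forms the side-chain enamine, which attacks one of the two enantiotopic ring carbonyls through a hydrogen-bonded chair-like transition state, so the quaternary carbon (C10) should be set as S, and the sulfonic acid dehydrates ketol 4 to the enone.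

**Step 3**
Reactants: 5 (S)-4,7a-dimethyl-2,3,7,7a-tetrahydro-1H-indene-1,5(6H)-dione
Product: 6 (1S,5S,7aS)-4,7a-dimethyl-2,3,5,6,7,7a-hexahydro-1H-indene-1,5-diol (both hydroxyls β)
Conditions: NaBH4 (1.2 equiv), CeCl3·7H2O, MeOH, −20 → 0 °C
Reagents that add atoms: none
Why: Luche reduction: cerium-activated 1,2-hydride delivery to both carbonyls from the α face (axial attack on the enone, as in steroidal 4-en-3-ones) should give the 3β-allylic alcohol needed for step 4 and the 9β-alcohol, whose configuration is irrelevant because it is oxidised in step 6.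

**Step 4**
Reactants: 6 (1S,5S,7aS)-4,7a-dimethyl-2,3,5,6,7,7a-hexahydro-1H-indene-1,5-diol
Product: 9 (1S,3aS,7aS)-4,7a-dimethyl-2,3,3a,6,7,7a-hexahydro-1H-inden-1-ol (trans-fused, Δ3 in eudesmane numbering), via Mitsunobu adduct 7 (not isolated), via allylic diazene 8 (not isolated)
Conditions: 2-nitrobenzenesulfonylhydrazide, PPh3, DEAD, N-methylmorpholine, −30 °C; then 23 °C
Reagents that add atoms: none
Why: Myers reductive 1,3-transposition: Mitsunobu displacement with inversion occurs only at the allylic carbinol (the neopentyl cyclopentanol cannot undergo SN2), sulfinate loss gives the 3α-diazene 8, and its retro-ene loss of N2 transfers hydrogen suprafacially to the α face of C5, which sets the trans ring fusion and leaves the trisubstituted Δ3 alkene.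

**Step 5**
Reactants: 9 (1S,3aS,7aS)-4,7a-dimethyl-2,3,3a,6,7,7a-hexahydro-1H-inden-1-ol
Product: 10 (1S,3aR,4R,7aS)-4,7a-dimethyloctahydro-1H-indene-1,4-diol (trans-fused; tertiary OH α, its methyl β)
Conditions: Co(acac)2 (20 mol %), PhSiH3, O2 (1 atm), THF, 0 °C → rt
Reagents that add atoms: dioxygen, O=O
Why: Mukaiyama hydration (Co–H hydrogen-atom transfer to C3 gives the tertiary C4 radical, Markovnikov): O2 should be captured on the α face because the β (axial) face of C4 is blocked by the syn-axial C10 methyl, giving the 4α-hydroxy-4β-methyl carbinol (C4 R).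

**Step 6**
Reactants: 10 (1S,3aR,4R,7aS)-4,7a-dimethyloctahydro-1H-indene-1,4-diol
Product: 11 (3aR,4R,7aS)-4-hydroxy-4,7a-dimethyloctahydro-1H-inden-1-one
Conditions: Dess–Martin periodinane, CH2Cl2, rt
Reagents that add atoms: none
Why: Dess–Martin oxidation converts only the secondary alcohol; the tertiary alcohol is inert and the ring-fusion centres cannot epimerise (C10 quaternary, C5 β to the carbonyl).

**Step 7**
Reactants: 11 (3aR,4R,7aS)-4-hydroxy-4,7a-dimethyloctahydro-1H-inden-1-one
Product: 12 bis-TMS derivative of 11 (silyl enol ether C9=C7 and tertiary TMS ether at C4)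
Conditions: TMSOTf (2.4 equiv), Et3N, CH2Cl2, 0 °C
Reagents that add atoms: trimethylsilyl trifluoromethanesulfonate, C[Si](C)(C)OS(=O)(=O)C(F)(F)F
Why: Soft enolisation/silylation: the ketone can enolise only toward C7 because C10 is quaternary, so a single silyl enol ether regioisomer forms, and the tertiary alcohol is capped as its TMS ether at the same time.

**Step 8**
Reactants: 12 bis-TMS derivative of 11
Product: 13 siloxycyclopropane (1-trimethylsilyloxybicyclo[3.1.0]hexane unit C9–C8–C7 fused to the trans-hydrindane, new CH2 on the α face, C4–OTMS retained)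
Conditions: Et2Zn, CH2I2, CH2Cl2, 0 °C → rt; pyridine quench
Reagents that add atoms: diiodomethane, ICI
Why: Furukawa–Simmons–Smith cyclopropanation: the electrophilic zinc carbenoid adds to the electron-rich silyl enol ether (the only alkene present), presumably from the α face opposite the angular methyl, and the two new stereocentres are destroyed again in step 9.

**Step 9**
Reactants: 13 siloxycyclopropane
Product: 16 (4aR,5R,8aS)-5-hydroxy-5,8a-dimethyl-4a,5,6,7,8,8a-hexahydronaphthalen-1(4H)-one (trans-fused Δ7-en-9-one), via β-chloroketone 14 (not isolated), via enone silyl ether 15 (not isolated)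
Conditions: FeCl3 (2.5 equiv), DMF, 0 °C → rt; then NaOAc, MeOH, reflux; 1 M HCl work-up
Reagents that add atoms: none
Why: Fe(III) converts the siloxycyclopropane into an iron(III) cyclopropoxide and oxidises it to a cyclopropyloxy radical, which undergoes β-scission of the internal C9–C7 bond to the ring-enlarged ketone with a secondary radical at C7; chlorine transfer from FeCl3 gives 14, acetate-induced E1cB loss of HCl gives the Δ7-en-9-one 15, and the acidic work-up frees the C4 alcohol. The closest known reaction is the Ito–Saegusa FeCl3 ring enlargement of 1-siloxybicyclo[n.1.0]alkanes to 2-cycloalkenones, here run on a cyclopentanone-derived bicyclo[3.1.0]hexane that is trans-fused to ring A. No ring is closed from a chain: ring B arises by one-carbon ring expansion of the five-membered ring C9–C10–C5–C6–C7 to the six-membered ring C9–C8–C7–C6–C5–C10, C8 being the carbon brought in by CH2I2. No stereocentre is created (the C7 chloride is transient and lost), and C4, C5 and C10 are untouched because C10 is quaternary and C5 is not enolisable. The selectivity needed is internal over external cyclopropane-bond scission, secured by the greater stability of the secondary C7 radical and the relief of bicyclic strain, and HCl loss only across C7–C8, secured by the absence of hydrogen on C10. The step delivers ring B in its final size with the C9 oxygen in place and C7 as an enone β-carbon for the axial delivery of the side chain in step 10.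

**Step 10**
Reactants: 16 (4aR,5R,8aS)-5-hydroxy-5,8a-dimethyl-4a,5,6,7,8,8a-hexahydronaphthalen-1(4H)-one
Product: 17 (4R,5R,7R,10S)-4-hydroxyeudesm-11(13)-en-9-one (7α-isopropenyl, axial)
Conditions: isopropenylmagnesium bromide (3 equiv), CuBr·SMe2 (20 mol %), THF, −78 → −30 °C; aq. NH4Cl
Reagents that add atoms: isopropenylmagnesium bromide, C=C(C)[Mg]Br
Why: Copper-catalysed conjugate addition of the Grignard reagent: stereoelectronically controlled axial attack on C7 from the α face (the face of the axial H-5, leading directly to the chair enolate, trans to the C10 methyl) should set C7 (R) with the isopropenyl group axial, while 1,2-addition is disfavoured at the neopentyl carbonyl.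

**Step 11**
Reactants: 17 (4R,5R,7R,10S)-4-hydroxyeudesm-11(13)-en-9-one
Product: 18 (4R,5R,7R,9S,10S)-eudesm-11(13)-ene-4,9-diol (9β-OH, equatorial)
Conditions: Li, NH3(l)/THF, t-BuOH, −78 °C; then NH4Cl
Reagents that add atoms: none
Why: Dissolving-metal reduction under thermodynamic control should give the equatorial 9β-alcohol (C9 S), because the axial epimer would be syn-axial to the C7 isopropenyl group; the isolated alkene is not reduced.

**Step 12**
Reactants: 18 (4R,5R,7R,9S,10S)-eudesm-11(13)-ene-4,9-diol; 19 (S)-3-methylpentanoic acid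
Product: 20 (4R,5R,7R,9S,10S)-4-hydroxyeudesm-11(13)-en-9-yl (S)-3-methylpentanoate
Conditions: EDC·HCl, DMAP, CH2Cl2, 0 °C → rt
Reagents that add atoms: none
Why: Steglich esterification (carbodiimide/DMAP acyl transfer): only the secondary equatorial C9 alcohol is acylated, the hindered tertiary C4 alcohol stays free, and the β-stereocentre of the acid cannot epimerise.

**Step 13**
Reactants: 20 (4R,5R,7R,9S,10S)-4-hydroxyeudesm-11(13)-en-9-yl (S)-3-methylpentanoate
Product: 21 (4R,5R,7R,9S,10S)-4,12-dihydroxyeudesm-11(13)-en-9-yl (S)-3-methylpentanoate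
Conditions: SeO2 (0.5 equiv), t-BuOOH, CH2Cl2, rt
Reagents that add atoms: tert-butyl hydroperoxide, CC(C)(C)OO (oxygen delivered through catalytic selenium dioxide, O=[Se]=O)
Why: Selenium dioxide allylic oxidation (ene reaction, then [2,3]-sigmatropic shift, Sharpless catalytic conditions) should functionalise the methyl group of the 1,1-disubstituted alkene in preference to the ring methine and keeps the exocyclic double bond in place.

**Step 14**
Reactants: 21 (4R,5R,7R,9S,10S)-4,12-dihydroxyeudesm-11(13)-en-9-yl (S)-3-methylpentanoate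
Product: 23 (4R,5R,7R,9S,10S)-4-hydroxy-9-[(S)-3-methylpentanoyloxy]eudesm-11(13)-en-12-oic acid (target), via enal 22 (not isolated)
Conditions: TEMPO (10 mol %), PhI(OAc)2, CH2Cl2, rt; then NaClO2, NaH2PO4, 2-methyl-2-butene, t-BuOH/H2O, 0 °C → rt
Reagents that add atoms: sodium chlorite, [Na+].[O-]Cl=O
Why: Oxoammonium (TEMPO/PhI(OAc)2) oxidation of the primary allylic alcohol to the enal, followed in the same flask by Pinnick oxidation, should give the acrylic acid; the ester, the tertiary alcohol and the α-methylene group are stable under these buffered conditions.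

**Compound list**
1 | 2-methylcyclopentane-1,3-dione | CC1C(=O)CCC1=O | starting material
2 | ethyl vinyl ketone (pent-1-en-3-one) | CCC(=O)C=C | starting material
3 | 2-methyl-2-(3-oxopentyl)cyclopentane-1,3-dione | CCC(=O)CCC1(C)C(=O)CCC1=O | intermediate
4 | cis-fused ketol, 3a-hydroxy-4,7a-dimethylhexahydroindane-1,5-dione (OH cis to the angular methyl; C4 epimers immaterial) | O=C1CC[C@]2(O)C(C)C(=O)CC[C@]12C | intermediate (not isolated)
5 | (S)-4,7a-dimethyl-2,3,7,7a-tetrahydro-1H-indene-1,5(6H)-dione | O=C1CCC2=C(C)C(=O)CC[C@]12C | intermediate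
6 | (1S,5S,7aS)-4,7a-dimethyl-2,3,5,6,7,7a-hexahydro-1H-indene-1,5-diol | O[C@H]1CCC2=C(C)[C@@H](O)CC[C@]12C | intermediate
7 | Mitsunobu adduct, N-amino-N-(2-nitrophenylsulfonyl)amine at the former allylic carbinol carbon (α, inverted) | O[C@H]1CCC2=C(C)[C@H](N(N)S(=O)(=O)c3ccccc3[N+](=O)[O-])CC[C@]12C | intermediate (not isolated)
8 | allylic monoalkyl diazene (N=NH α) | O[C@H]1CCC2=C(C)[C@H](N=N)CC[C@]12C | intermediate (not isolated)
9 | (1S,3aS,7aS)-4,7a-dimethyl-2,3,3a,6,7,7a-hexahydro-1H-inden-1-ol (trans-fused) | O[C@H]1CC[C@H]2C(C)=CCC[C@]12C | intermediate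
10 | (1S,3aR,4R,7aS)-4,7a-dimethyloctahydro-1H-indene-1,4-diol | O[C@H]1CC[C@H]2[C@](C)(O)CCC[C@]12C | intermediate
11 | (3aR,4R,7aS)-4-hydroxy-4,7a-dimethyloctahydro-1H-inden-1-one | O=C1CC[C@H]2[C@](C)(O)CCC[C@]12C | intermediate
12 | bis-TMS derivative of 11 (silyl enol ether and tertiary silyl ether) | C[Si](C)(C)OC1=CC[C@H]2[C@](C)(O[Si](C)(C)C)CCC[C@]12C | intermediate
13 | siloxycyclopropane (cyclopropanated 12, CH2 on the α face) | C[Si](C)(C)O[C@@]12C[C@@H]1C[C@H]1[C@](C)(O[Si](C)(C)C)CCC[C@]21C | intermediate
14 | β-chloroketone, 7-chloro-trans-decalin-9-one with C4–OTMS (epimers at C–Cl immaterial) | O=C1CC(Cl)C[C@H]2[C@](C)(O[Si](C)(C)C)CCC[C@]12C | intermediate (not isolated)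
15 | enone silyl ether (C4–OTMS form of 16) | O=C1C=CC[C@H]2[C@](C)(O[Si](C)(C)C)CCC[C@]12C | intermediate (not isolated)
16 | (4aR,5R,8aS)-5-hydroxy-5,8a-dimethyl-4a,5,6,7,8,8a-hexahydronaphthalen-1(4H)-one | O=C1C=CC[C@H]2[C@](C)(O)CCC[C@]12C | intermediate
17 | (4R,5R,7R,10S)-4-hydroxyeudesm-11(13)-en-9-one | C=C(C)[C@H]1CC(=O)[C@@]2(C)CCC[C@@](C)(O)[C@@H]2C1 | intermediate
18 | (4R,5R,7R,9S,10S)-eudesm-11(13)-ene-4,9-diol | C=C(C)[C@H]1C[C@H](O)[C@@]2(C)CCC[C@@](C)(O)[C@@H]2C1 | intermediate
19 | (S)-3-methylpentanoic acid | OC(=O)C[C@@H](C)CC | starting material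
20 | (4R,5R,7R,9S,10S)-4-hydroxyeudesm-11(13)-en-9-yl (S)-3-methylpentanoate | C=C(C)[C@H]1C[C@H](OC(=O)C[C@@H](C)CC)[C@@]2(C)CCC[C@@](C)(O)[C@@H]2C1 | intermediate
21 | (4R,5R,7R,9S,10S)-4,12-dihydroxyeudesm-11(13)-en-9-yl (S)-3-methylpentanoate | C=C(CO)[C@H]1C[C@H](OC(=O)C[C@@H](C)CC)[C@@]2(C)CCC[C@@](C)(O)[C@@H]2C1 | intermediate
22 | enal, (4R,5R,7R,9S,10S)-4-hydroxy-12-oxoeudesm-11(13)-en-9-yl (S)-3-methylpentanoate | C=C(C=O)[C@H]1C[C@H](OC(=O)C[C@@H](C)CC)[C@@]2(C)CCC[C@@](C)(O)[C@@H]2C1 | intermediate (not isolated)
23 | (4R,5R,7R,9S,10S)-4-hydroxy-9-[(S)-3-methylpentanoyloxy]eudesm-11(13)-en-12-oic acid | C=C(C(=O)O)[C@H]1C[C@H](OC(=O)C[C@@H](C)CC)[C@@]2(C)CCC[C@@](C)(O)[C@@H]2C1 | target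

**Step count and risks**
Total steps: 14. Longest linear sequence: 14 (from 1 and 2; acid 19 enters at step 12).

Steps most likely to fail:

- Step 4. The trans ring fusion depends on clean β-selectivity in the preceding reduction and on the Mitsunobu reaction taking place only at the allylic hydroxyl; facial leakage or reaction at the second hydroxyl would erode the fusion stereochemistry.

- Step 5. Oxygen capture at the planar C4 radical may show poor facial selectivity, and hydroperoxide or ketone by-products may form. Fallback, setting out from 9 and coming back at 10: m-CPBA epoxidation (NaHCO3, CH2Cl2), which attacks the α face for the same steric reason, gives the 3α,4α-epoxide F1; LiEt3BH opens it by hydride attack at the less substituted C3, leaving the C4–O bond untouched, to give 10.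

- Step 13. The ene reaction may occur at the C7 methine in place of the methyl group, or over-oxidation may take place. Fallback, setting out from 20 and coming back at 22: ene-type chlorination with hypochlorous acid (Ca(OCl)2, solid CO2, CH2Cl2/H2O) gives the allylic chloride F2; Ganem oxidation (Me3NO, DMSO) converts it into the enal 22, which is carried through the chlorite half of step 14 to 23.

**Further compounds**
F1 | step 5 | 3α,4α-epoxide of 9 | O[C@H]1CC[C@H]2[C@]3(C)O[C@@H]3CC[C@]12C
F2 | step 13 | allylic chloride (12-chloro analogue of 20) | C=C(CCl)[C@H]1C[C@H](OC(=O)C[C@@H](C)CC)[C@@]2(C)CCC[C@@](C)(O)[C@@H]2C1
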